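Remark on the chemistry: centres that are erased later (the carbinol carbon of 7, 17 and 26, C3 of 19, the methine carbons of 26 and 27) are carried as epimer mixtures and left undefined in the SMILES. The configurations of 12 and 14 were checked against each other (inversion only at the sulfonate carbon) and against the target; no correction was needed.

## Structural features

The target joins three units: a bicyclo[3.1.0]hex-2-ene core (cyclopentene ring A fused to cyclopropane ring B), a 2-methoxy-3,5-dimethyl-4-pyranone bound through its C6 to the apex C6 of ring B, and a 3-oxopent-1-en-2-yl chain on C4. Four contiguous stereocentres sit on the core: the methylated quaternary fusion carbon C1, the fusion methine C5, the quaternary apex C6 (methyl endo over ring A, pyranone exo) and the allylic methine C4, whose chain is anti to ring B. The fragile parts are: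
- the vinylcyclopropane, which acids and electrophiles open;
- the doubly allylic C4–H, through which base can move the side-chain alkene or epimerise C4;
- the 1-substituted vinyl ketone, a strong Michael acceptor;
- the α-methoxy-γ-pyranone, which hard nucleophiles attack and which is regiochemically delicate to make.

The real difficulty is the pair of adjacent quaternary carbons C1 and C6 on a three-membered ring, with defined endo/exo placement at C6 and the correct absolute sense relative to C4. The key step uses the fact that C4–C5–C6–C1–C2–C3 becomes a six-membered carbocycle once the C1–C5 bond is removed. That carbocycle is the ring of a monoterpene ketone: C4 with its isopropenyl group is the terpene stereocentre, C6 the former carbonyl carbon and C1 the methyl-bearing alkene carbon. Closing C1–C5 across this ring, by an enolate at C1 displacing a leaving group on C5, makes ring B and contracts the six-membered ring to ring A in one event.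

## Logic of the disconnections

**31 to 29.** No skeletal bond is cut; the vinyl ketone carbonyl is traced back to a silyl-protected carbinol (through 30). The reason is the acceptor reactivity of the enone, which no base or nucleophile of the earlier steps would spare. The demand is a neutral desilylation and a mild final oxidation.

**29 to 23 and 24.** The pyranone is cut at the ring O–C(=O) bond, at the O–CH3 bond and at the C–C bond between the carbon attached to the core and its ring neighbour. This is the polyketide seam: an aldehyde on C6 without α-hydrogens plus a five-carbon keto ester. The gain is the whole heterocycle. The demands are an aldol addition at a neopentyl-type aldehyde, oxidation and lactonisation (26, 27, 28), and methylation at the lactone carbonyl oxygen rather than at the 4-hydroxyl.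

**23 to 20.** The C2–H bond is traced to a C2–O triflate and the aldehyde to a protected primary alcohol (22, 21). The reason is timing: the acetal is removed while C2=C3 is still deactivated by the sulfonate, and the electron-rich vinylcyclopropane appears only afterwards. The demands are an acetal cleavage that spares the silyl ether and a hydride transfer from palladium that does not open ring B.

**20 to 18.** The C3–CH3 bond and the C2–O sulfonate bond are cut (through 19). The ketone left at C2 by the key step is the handle, and only C3 can be enolised because C1 is quaternary. The gain is one methyl group and the ring alkene. The demand is clean monoalkylation.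

**18 to 14.** The bond between the carbinol carbon and the ethyl group is cut, then the C–O bond on the former allylic methyl (17, 16, 15). The isopropenyl group is thus a latent 3-oxopent-1-en-2-yl group. The demands are an allylic oxidation that takes the methyl group and not C4–H or the ketone α-methylene, and a Grignard addition that chooses the aldehyde over the ring ketone.

**14 to 12 (key).** The C1–C5 bond, common to both rings, is cut. This turns the bicycle into a monocycle and trades two stereocentres (C1, C5) for one oxygen-bearing centre. The demands are an enolate fixed on the C1 side (13, stored as the enol acetate) and a sulfonate on the future C5 that is trans to the isopropenyl group and cis to the future C6 methyl, so that rear-side attack is possible.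

**12 to 8.** The C–CH3 bond at the future C6 is cut; sulfonate and acetate are functional-group changes (11, 10). Conjugate addition creates the quaternary carbon and, in the same act, the regiodefined enolate 9. The demands are methyl delivery anti to the isopropenyl group (syn to the silyloxy group), a γ-oxygen that is a poor leaving group during the cuprate step, and a desilylation that spares the enol acetate.

**8 to 4 and 5.** The C–CH2O bond is cut and the oxygen is moved back by a 1,3-transposition (through 7 and 6). This carries the carbonyl from the future C2 to the future C6 and delivers the one-carbon arm. The gain is a return to the terpene skeleton. The demands are 1,2-addition without enolisation and an oxidative rearrangement that tolerates acetal and silyl ether.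

**4 to 1.** The C–O bond at the α′ carbon (future C5) is cut (through 3 and 2). This oxygen is the later leaving group, and removing it arrives at the commercial terpene. The demand is hydroxylation trans to the isopropenyl group.

## Other disconnections considered

**Alternative 1:** The cut is C4–C5, seen as the residue of a C–N–C unit. The core is derived from the secondary amine tert-butyldimethyl({4,6,7-trimethyl-3-[(trimethylsilyl)ethynyl]-2-azabicyclo[4.1.0]hept-4-en-7-yl}methoxy)silane A2, reached from 3,5-dimethylpyridine A1 by alkynylative dearomatisation and cyclopropanation of the remaining enamine-type double bond. In the forward key step an anomeric N-alkoxy-N-acyloxy amide aminates the ring nitrogen, the 1,1-diazene loses dinitrogen and the two former α-carbons join to give the alkynyl bicyclohexene A3.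
- In its favour: a flat, cheap heteroaromatic start carries both ring methyl groups. The alkyne at C4 is a more compact precursor of the 1-acylvinyl chain than the isopropenyl group, which costs five operations in the chosen plan (steps 9–11, 21, 22); on this point the alternative is better.
- Against it: the absolute configuration must come from an asymmetric dearomatisation, whereas the chosen plan inherits it from 1. The cyclopropanation must build two adjacent quaternary carbons on a trisubstituted enamine with endo/exo control, a problem that the six-membered-ring cuprate addition of step 5 avoids. The extrusion passes through a short-lived 1,4-diradical whose C4 end is allylic and propargylic and whose C5 end is an unstabilised cyclopropyl radical, so the C4 configuration is less secure than in the stereospecific SN2 closure of step 8.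
- Comparison: the alternative would plausibly reach the core in fewer steps than the eight needed for 14, and is better there. It is weaker in stereochemical certainty.

**Alternative 2:** The cut is C5–C6, after undoing a ring contraction. The cyclobutanone 7-chloro-1,3,7-trimethylbicyclo[3.2.0]hept-2-en-6-one A6 (chlorine exo, methyl endo) would come from the [2+2] cycloaddition of chloro(methyl)ketene A5 to 1,3-dimethylcyclopenta-1,3-diene A4. In the forward key step methoxide adds to the carbonyl and the C5–acyl bond shifts to the chlorine-bearing carbon with inversion (quasi-Favorskii, semibenzilic type), giving methyl 1,3,6-trimethylbicyclo[3.1.0]hex-2-ene-6-carboxylate A7.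
- In its favour: two or three steps give a core with both quaternary carbons and methyl endo, since the larger ketene substituent prefers the endo position and the exo chloride is the one aligned for migration. C6 arrives at the ester oxidation level, so the dianion of 24 could be acylated directly; this is better than the deprotection and oxidation of steps 14 and 16.
- Against it: A7 is racemic unless resolved. The diene A4 equilibrates by hydrogen shifts and offers two different double bonds. C4 of A7 is a bare allylic methylene, so the side chain would have to be introduced there, anti to ring B, on an acid-sensitive vinylcyclopropane. The chosen plan has this carbon, its substituent and its configuration from the first step.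
- Comparison: mechanistically the two are equal, both being intramolecular displacements with inversion at one carbon. The alternative is clearly shorter to the core and less settled beyond it.

**Alternative 3:** The cut takes C1–C5 and C5–C6 together and leads to the acyclic enyne tert-butyl{[(E)-1-(4-methoxybenzyloxy)-2,3,5-trimethylhept-2-en-6-yn-4-yl]oxy}dimethylsilane A8. In the forward key step (Ph3P)AuCl/AgSbF6 (monovalent gold) activates the terminal alkyne, the tetrasubstituted alkene attacks it, and the cyclopropyl gold carbene collapses by a 1,2-hydrogen shift to tert-butyl{[6-(4-methoxybenzyloxymethyl)-1,3,6-trimethylbicyclo[3.1.0]hex-3-en-2-yl]oxy}dimethylsilane A9.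
- In its favour: two C–C bonds, both rings and three stereocentres form in one catalytic step, which is better than step 8 (one bond, one ring). The E alkene geometry passes stereospecifically into the C6 configuration, and the carbinol, available by asymmetric carbonyl addition, steers the facial selectivity.
- Against it: A9 has its functionality one position off (alkene at C3=C4, oxygen at C2). An allylic transposition with C–C bond formation at C4, on the face of the departing oxygen, would be needed on a cyclopropylcarbinyl system that ionises easily. A tetrasubstituted alkene is also a demanding nucleophile for the gold-activated alkyne.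
- Comparison: the mechanism is cationic, against the anionic and stereospecific closure chosen here. The step count to the core is equal or slightly better, and the total is probably similar once the transposition is paid for.

Key step: step 8

## Route

Step 1
Reactants: 1 (S)-carvone
Product: 3 (5R,6R)-6-hydroxy-2-methyl-5-(prop-1-en-2-yl)cyclohex-2-en-1-one (hydroxyl trans to isopropenyl), via silyl dienol ether 2 (not isolated)
Conditions: LiN(iPr)2, THF, −78 °C; Me3SiCl; then mCPBA, NaHCO3, CH2Cl2, −20 °C; then 1 M HCl, THF, 0 °C
Reagents that add atoms: mCPBA, OOC(=O)c1cccc(Cl)c1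
Why: Kinetic deprotonation takes the α′ hydrogen and gives the cross-conjugated silyl dienol ether, whose enol ether double bond is epoxidised faster than the isopropenyl group (Rubottom oxidation). The peracid should approach anti to the neighbouring isopropenyl group, which sets the new carbinol centre trans to it.

Step 2
Reactants: 3 (5R,6R)-6-hydroxy-2-methyl-5-(prop-1-en-2-yl)cyclohex-2-en-1-one
Product: 4 (5R,6R)-6-[(tert-butyldimethylsilyl)oxy]-2-methyl-5-(prop-1-en-2-yl)cyclohex-2-en-1-one
Conditions: TBSCl, imidazole, DMF, rt
Reagents that add atoms: TBSCl, CC(C)(C)[Si](C)(C)Cl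
Why: Standard silylation of a secondary α-hydroxy ketone. The silyl ether keeps this oxygen a poor leaving group through the organolithium, chromium and cuprate steps, where a sulfonate would be lost by reductive elimination.

Step 3
Reactants: 4 (5R,6R)-6-[(tert-butyldimethylsilyl)oxy]-2-methyl-5-(prop-1-en-2-yl)cyclohex-2-en-1-one; 5 tributyl[(methoxymethoxy)methyl]stannane
Product: 7 (5R,6R)-6-[(tert-butyldimethylsilyl)oxy]-1-[(methoxymethoxy)methyl]-2-methyl-5-(prop-1-en-2-yl)cyclohex-2-en-1-ol (C1 epimers), via (methoxymethoxy)methyllithium 6 (not isolated)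
Conditions: n-BuLi, THF, −78 °C; then 4, −78 °C; NH4Cl (aq), −78 °C → rt
Reagents that add atoms: none
Why: Tin–lithium exchange gives the α-alkoxymethyllithium, a hard nucleophile that adds 1,2 to the enone. The carbinol configuration is irrelevant because this carbon becomes sp2 in step 4, and the cold quench keeps the lithium alkoxide from taking over the neighbouring silyl group.

Step 4
Reactants: 7 (5R,6R)-6-[(tert-butyldimethylsilyl)oxy]-1-[(methoxymethoxy)methyl]-2-methyl-5-(prop-1-en-2-yl)cyclohex-2-en-1-ol
Product: 8 (4R,5R)-4-[(tert-butyldimethylsilyl)oxy]-3-[(methoxymethoxy)methyl]-2-methyl-5-(prop-1-en-2-yl)cyclohex-2-en-1-one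
Conditions: [C5H5NH][CrO3Cl], NaOAc, 4 Å MS, CH2Cl2, rt
Reagents that add atoms: pyridinium chlorochromate [C5H5NH][CrO3Cl] (oxygen of the new carbonyl group), [O-][Cr](=O)(=O)Cl.c1cc[nH+]cc1
Why: Babler–Dauben oxidative transposition: the tertiary allylic chromate ester undergoes a [3,3] shift and the resulting secondary chromate is oxidised to the enone by hexavalent chromium. The acetate buffer protects acetal and silyl ether.

Step 5
Reactants: 8 (4R,5R)-4-[(tert-butyldimethylsilyl)oxy]-3-[(methoxymethoxy)methyl]-2-methyl-5-(prop-1-en-2-yl)cyclohex-2-en-1-one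
Product: 10 (3S,4R,5R)-4-[(tert-butyldimethylsilyl)oxy]-3-[(methoxymethoxy)methyl]-2,3-dimethyl-5-(prop-1-en-2-yl)cyclohex-1-en-1-yl acetate, via lithium enolate 9 (not isolated)
Conditions: Me2CuLi (from CuI and MeLi), Et2O, −20 → 0 °C; then Ac2O, 0 °C → rt
Reagents that add atoms: Me2CuLi, [Li+].C[Cu-]C; acetic anhydride, CC(=O)OC(C)=O
Why: Cuprate 1,4-addition creates the quaternary carbon. Axial attack on the half-chair with silyloxy and isopropenyl groups both equatorial should deliver methyl trans to the isopropenyl group, as is usual for 5-substituted cyclohexenones, and therefore cis to the silyloxy group. O-acetylation of the lithium enolate stores its regiochemistry as the enol acetate.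

Step 6
Reactants: 10 (3S,4R,5R)-4-[(tert-butyldimethylsilyl)oxy]-3-[(methoxymethoxy)methyl]-2,3-dimethyl-5-(prop-1-en-2-yl)cyclohex-1-en-1-yl acetate
Product: 11 (3S,4R,5R)-4-hydroxy-3-[(methoxymethoxy)methyl]-2,3-dimethyl-5-(prop-1-en-2-yl)cyclohex-1-en-1-yl acetate
Conditions: HF·pyridine, pyridine, THF, 0 °C → rt
Reagents that add atoms: none
Why: Buffered hydrogen fluoride cleaves the hindered silyl ether without touching the enol acetate or the acetal; a basic fluoride source would attack the enol ester.

Step 7
Reactants: 11 (3S,4R,5R)-4-hydroxy-3-[(methoxymethoxy)methyl]-2,3-dimethyl-5-(prop-1-en-2-yl)cyclohex-1-en-1-yl acetate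
Product: 12 (3S,4R,5R)-3-[(methoxymethoxy)methyl]-2,3-dimethyl-4-[(methylsulfonyl)oxy]-5-(prop-1-en-2-yl)cyclohex-1-en-1-yl acetate (sulfonate cis to the C3 methyl and trans to isopropenyl)
Conditions: MsCl, Et3N, CH2Cl2, −20 → 0 °C
Reagents that add atoms: methanesulfonyl chloride, CS(=O)(=O)Cl
Why: Mesylation through the sulfene works on hindered, neopentyl-type secondary alcohols and retains the C–O configuration. The amine base does not disturb the enol acetate.

Step 8
Reactants: 12 (3S,4R,5R)-3-[(methoxymethoxy)methyl]-2,3-dimethyl-4-[(methylsulfonyl)oxy]-5-(prop-1-en-2-yl)cyclohex-1-en-1-yl acetate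
Product: 14 (1S,4S,5S,6S)-6-[(methoxymethoxy)methyl]-1,6-dimethyl-4-(prop-1-en-2-yl)bicyclo[3.1.0]hexan-2-one (C6 methyl endo; isopropenyl anti to the cyclopropane), via lithium enolate 13 (not isolated)
Conditions: MeLi (2.1 equiv), THF, −78 °C → rt; NH4Cl (aq)
Reagents that add atoms: none
Why: Two equivalents of MeLi attack the acetyl carbonyl of 12 (enol ester cleavage by an alkyllithium) and release the lithium enolate 13 with its double bond fixed between C1 and C2 of the cyclohexene, lithium tert-butoxide being the by-product. The enolate carbon C2 then displaces the sulfonate on C4 from the rear in an intramolecular SN2 reaction, the known base-induced 1,3-elimination of γ-sulfonyloxy ketones to bicyclo[3.1.0]hexan-2-ones. The cyclopropane closes in the 3-exo-tet mode; the cyclopentanone is not closed separately but is what remains of the six-membered ring once the transannular bond exists. The new methine (C5 of 14) is set by inversion at the sulfonate carbon, so it traces back to the trans hydroxylation of step 1. The new quaternary fusion carbon (C1 of 14) has no freedom, because only the enolate face that reaches the σ* orbital of the C–O bond can give the cis-fused bicycle. With the sulfonate trans to the isopropenyl group and cis to the C3 methyl, the half-chair that holds sulfonate and isopropenyl equatorial puts the C–O bond in a W relationship to the enolate p-orbital and the axial C3 methyl over the forming five-membered ring; this should give methyl endo, the alkoxymethyl arm exo and isopropenyl anti to the cyclopropane. The step needs the enolate on the C2 side and not on the C6 side, which could close a different cyclopropane; the enol acetate written in step 5 secures this, and ring closure is expected to outrun proton exchange with ketone already formed. O-alkylation is excluded because it would give a bridgehead enol ether.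

Step 9
Reactants: 14 (1S,4S,5S,6S)-6-[(methoxymethoxy)methyl]-1,6-dimethyl-4-(prop-1-en-2-yl)bicyclo[3.1.0]hexan-2-one
Product: 16 6-[(methoxymethoxy)methyl]-1,6-dimethyl-4-(3-oxoprop-1-en-2-yl)bicyclo[3.1.0]hexan-2-one (ring configuration as in 14), via allylic alcohol 15 (not isolated)
Conditions: SeO2 (cat.), t-BuOOH, CH2Cl2, rt; then MnO2, CH2Cl2, rt
Reagents that add atoms: tert-butyl hydroperoxide (oxygen atom, passed on through SeO2), CC(C)(C)OO
Why: Riley-type allylic oxidation (ene reaction, then [2,3] shift) of a 1,1-disubstituted alkene takes the methyl group in preference to the tertiary C4–H, and at room temperature with catalytic selenium the ketone α-methylene should be left alone. MnO2 then converges the alcohol/aldehyde mixture on the enal.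

Step 10
Reactants: 16 6-[(methoxymethoxy)methyl]-1,6-dimethyl-4-(3-oxoprop-1-en-2-yl)bicyclo[3.1.0]hexan-2-one
Product: 17 4-(3-hydroxypent-1-en-2-yl)-6-[(methoxymethoxy)methyl]-1,6-dimethylbicyclo[3.1.0]hexan-2-one (carbinol epimers; ring configuration as in 14)
Conditions: EtMgBr (1.1 equiv), THF, −78 °C; NH4Cl (aq)
Reagents that add atoms: ethylmagnesium bromide, CC[Mg]Br
Why: Grignard 1,2-addition to the 2-substituted propenal. The aldehyde is far more electrophilic than the cyclopropyl ketone, which is flanked by the quaternary C1; both carbinol epimers converge in step 22.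

Step 11
Reactants: 17 4-(3-hydroxypent-1-en-2-yl)-6-[(methoxymethoxy)methyl]-1,6-dimethylbicyclo[3.1.0]hexan-2-one
Product: 18 4-{3-[(tert-butyldimethylsilyl)oxy]pent-1-en-2-yl}-6-[(methoxymethoxy)methyl]-1,6-dimethylbicyclo[3.1.0]hexan-2-one
Conditions: TBSCl, imidazole, DMF, rt
Reagents that add atoms: TBSCl, CC(C)(C)[Si](C)(C)Cl
Why: Standard silylation of a secondary allylic alcohol; the chloride with imidazole does not enolise the ketone. The latent enone stays masked until the end.

Step 12
Reactants: 18 4-{3-[(tert-butyldimethylsilyl)oxy]pent-1-en-2-yl}-6-[(methoxymethoxy)methyl]-1,6-dimethylbicyclo[3.1.0]hexan-2-one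
Product: 19 4-{3-[(tert-butyldimethylsilyl)oxy]pent-1-en-2-yl}-6-[(methoxymethoxy)methyl]-1,3,6-trimethylbicyclo[3.1.0]hexan-2-one (C3 epimers)
Conditions: LiN(iPr)2, THF, −78 °C; MeI, −78 → −20 °C
Reagents that add atoms: iodomethane, CI
Why: Only C3 carries α-hydrogens, so the lithium enolate is regiodefined and is methylated there. The C3 configuration is erased in step 13.

Step 13
Reactants: 19 4-{3-[(tert-butyldimethylsilyl)oxy]pent-1-en-2-yl}-6-[(methoxymethoxy)methyl]-1,3,6-trimethylbicyclo[3.1.0]hexan-2-one
Product: 20 4-{3-[(tert-butyldimethylsilyl)oxy]pent-1-en-2-yl}-6-[(methoxymethoxy)methyl]-1,3,6-trimethylbicyclo[3.1.0]hex-2-en-2-yl trifluoromethanesulfonate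
Conditions: KN(SiMe3)2, THF, −78 → 0 °C; PhNTf2
Reagents that add atoms: N-phenylbis(trifluoromethanesulfonimide), O=S(=O)(N(c1ccccc1)S(=O)(=O)C(F)(F)F)C(F)(F)F
Why: Removal of the remaining C3–H gives the only possible enolate, which is O-sulfonylated to the enol triflate; C2=C3 is now in place with the methyl on C3.

Step 14
Reactants: 20 4-{3-[(tert-butyldimethylsilyl)oxy]pent-1-en-2-yl}-6-[(methoxymethoxy)methyl]-1,3,6-trimethylbicyclo[3.1.0]hex-2-en-2-yl trifluoromethanesulfonate
Product: 21 4-{3-[(tert-butyldimethylsilyl)oxy]pent-1-en-2-yl}-6-(hydroxymethyl)-1,3,6-trimethylbicyclo[3.1.0]hex-2-en-2-yl trifluoromethanesulfonate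
Conditions: Me2BBr, CH2Cl2, −78 °C; then NaHCO3 (aq)
Reagents that add atoms: none
Why: Dimethylboron bromide cleaves acetal-type ethers at low temperature by bromide attack on the activated O–CH2–O unit and should leave the silyl ether and the alkenes alone. The step is placed here because the C2=C3 bond is still deactivated by the triflate, so the acid-sensitive vinylcyclopropane is not yet present.

Step 15
Reactants: 21 4-{3-[(tert-butyldimethylsilyl)oxy]pent-1-en-2-yl}-6-(hydroxymethyl)-1,3,6-trimethylbicyclo[3.1.0]hex-2-en-2-yl trifluoromethanesulfonate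
Product: 22 (4-{3-[(tert-butyldimethylsilyl)oxy]pent-1-en-2-yl}-1,3,6-trimethylbicyclo[3.1.0]hex-2-en-6-yl)methanol
Conditions: Pd(OAc)2 (cat.), PPh3, HCO2H, n-Bu3N, DMF, 60 °C
Reagents that add atoms: none
Why: Palladium-catalysed formate reduction of an enol triflate: oxidative addition to zerovalent palladium, exchange for formate, loss of CO2 and reductive elimination replace C–O by C–H without moving the double bond. A 1-cyclopropylvinyl palladium species has no easy ring-opening path.

Step 16
Reactants: 22 (4-{3-[(tert-butyldimethylsilyl)oxy]pent-1-en-2-yl}-1,3,6-trimethylbicyclo[3.1.0]hex-2-en-6-yl)methanol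
Product: 23 4-{3-[(tert-butyldimethylsilyl)oxy]pent-1-en-2-yl}-1,3,6-trimethylbicyclo[3.1.0]hex-2-ene-6-carbaldehyde
Conditions: Dess–Martin periodinane, NaHCO3, CH2Cl2, 0 °C → rt
Reagents that add atoms: none
Why: Buffered periodinane oxidation of a primary alcohol. The aldehyde has no α-hydrogen and cannot epimerise or enolise.

Step 17
Reactants: 23 4-{3-[(tert-butyldimethylsilyl)oxy]pent-1-en-2-yl}-1,3,6-trimethylbicyclo[3.1.0]hex-2-ene-6-carbaldehyde; 24 methyl 2-methyl-3-oxopentanoate
Product: 26 methyl 5-(4-{3-[(tert-butyldimethylsilyl)oxy]pent-1-en-2-yl}-1,3,6-trimethylbicyclo[3.1.0]hex-2-en-6-yl)-5-hydroxy-2,4-dimethyl-3-oxopentanoate (epimer mixture), via sodium lithium dianion 25 (not isolated)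
Conditions: 24, NaH then n-BuLi, THF, 0 °C; then 23, −78 °C; NH4Cl (aq)
Reagents that add atoms: none
Why: The β-keto ester dianion reacts at its more nucleophilic γ-carbon in an aldol addition to the aldehyde. The new centres are all removed in steps 18 and 19.

Step 18
Reactants: 26 methyl 5-(4-{3-[(tert-butyldimethylsilyl)oxy]pent-1-en-2-yl}-1,3,6-trimethylbicyclo[3.1.0]hex-2-en-6-yl)-5-hydroxy-2,4-dimethyl-3-oxopentanoate
Product: 27 methyl 5-(4-{3-[(tert-butyldimethylsilyl)oxy]pent-1-en-2-yl}-1,3,6-trimethylbicyclo[3.1.0]hex-2-en-6-yl)-2,4-dimethyl-3,5-dioxopentanoate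
Conditions: Dess–Martin periodinane, NaHCO3, CH2Cl2, rt
Reagents that add atoms: none
Why: Periodinane oxidation of a β-hydroxy ketone to the 1,3-diketone is the standard entry to β,δ-diketo esters. The mild, buffered conditions avoid retro-aldol cleavage.

Step 19
Reactants: 27 methyl 5-(4-{3-[(tert-butyldimethylsilyl)oxy]pent-1-en-2-yl}-1,3,6-trimethylbicyclo[3.1.0]hex-2-en-6-yl)-2,4-dimethyl-3,5-dioxopentanoate
Product: 28 6-(4-{3-[(tert-butyldimethylsilyl)oxy]pent-1-en-2-yl}-1,3,6-trimethylbicyclo[3.1.0]hex-2-en-6-yl)-4-hydroxy-3,5-dimethyl-2H-pyran-2-one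
Conditions: DBU, toluene, 60 °C
Reagents that add atoms: none
Why: Base-mediated lactonisation: the enol oxygen of the δ-ketone attacks the ester and methanol is lost, giving the 4-hydroxy-2-pyranone.

Step 20
Reactants: 28 6-(4-{3-[(tert-butyldimethylsilyl)oxy]pent-1-en-2-yl}-1,3,6-trimethylbicyclo[3.1.0]hex-2-en-6-yl)-4-hydroxy-3,5-dimethyl-2H-pyran-2-one
Product: 29 6-(4-{3-[(tert-butyldimethylsilyl)oxy]pent-1-en-2-yl}-1,3,6-trimethylbicyclo[3.1.0]hex-2-en-6-yl)-2-methoxy-3,5-dimethyl-4H-pyran-4-one
Conditions: MeOTf, 2,6-di-tert-butylpyridine, CH2Cl2, 0 °C → rt; NaHCO3 (aq)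
Reagents that add atoms: methyl trifluoromethanesulfonate, COS(=O)(=O)C(F)(F)F
Why: A hard methylating agent alkylates the neutral hydroxypyranone at its more basic lactone carbonyl oxygen, and proton loss from the pyrylium ion gives the 2-methoxy-4-pyranone. The hindered pyridine takes up the triflic acid without deprotonating the substrate, which protects the vinylcyclopropane and the silyl ether.

Step 21
Reactants: 29 6-(4-{3-[(tert-butyldimethylsilyl)oxy]pent-1-en-2-yl}-1,3,6-trimethylbicyclo[3.1.0]hex-2-en-6-yl)-2-methoxy-3,5-dimethyl-4H-pyran-4-one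
Product: 30 6-[4-(3-hydroxypent-1-en-2-yl)-1,3,6-trimethylbicyclo[3.1.0]hex-2-en-6-yl]-2-methoxy-3,5-dimethyl-4H-pyran-4-one (carbinol epimers)
Conditions: Bu4NF, AcOH, THF, 0 °C → rt
Reagents that add atoms: none
Why: Fluoride desilylation buffered with acetic acid is neither acidic enough for the vinylcyclopropane nor basic enough for the pyranone.

Step 22
Reactants: 30 6-[4-(3-hydroxypent-1-en-2-yl)-1,3,6-trimethylbicyclo[3.1.0]hex-2-en-6-yl]-2-methoxy-3,5-dimethyl-4H-pyran-4-one
Product: 31 2-methoxy-3,5-dimethyl-6-[(1S,4R,5R,6S)-1,3,6-trimethyl-4-(3-oxopent-1-en-2-yl)bicyclo[3.1.0]hex-2-en-6-yl]-4H-pyran-4-one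
Conditions: Dess–Martin periodinane, NaHCO3, CH2Cl2, 0 °C
Reagents that add atoms: none
Why: Buffered periodinane oxidation of the allylic alcohol unveils the vinyl ketone last, under neutral conditions that should neither epimerise C4 nor move the exocyclic double bond. Both carbinol epimers give the same ketone.

## Compound list

1 | (S)-carvone, (5S)-2-methyl-5-(prop-1-en-2-yl)cyclohex-2-en-1-one | CC1=CC[C@@H](CC1=O)C(C)=C | starting material
2 | trimethyl{[6-methyl-3-(prop-1-en-2-yl)cyclohexa-1,5-dien-1-yl]oxy}silane (C3 as in 1; not isolated) | CC1=CC[C@@H](C=C1O[Si](C)(C)C)C(C)=C | intermediate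
3 | (5R,6R)-6-hydroxy-2-methyl-5-(prop-1-en-2-yl)cyclohex-2-en-1-one (hydroxyl trans to isopropenyl) | CC1=CC[C@H](C(C)=C)[C@@H](O)C1=O | intermediate
4 | (5R,6R)-6-[(tert-butyldimethylsilyl)oxy]-2-methyl-5-(prop-1-en-2-yl)cyclohex-2-en-1-one | CC1=CC[C@H](C(C)=C)[C@@H](O[Si](C)(C)C(C)(C)C)C1=O | intermediate
5 | tributyl[(methoxymethoxy)methyl]stannane | CCCC[Sn](CCCC)(CCCC)COCOC | starting material
6 | (methoxymethoxy)methyllithium (not isolated) | [Li]COCOC | intermediate
7 | (5R,6R)-6-[(tert-butyldimethylsilyl)oxy]-1-[(methoxymethoxy)methyl]-2-methyl-5-(prop-1-en-2-yl)cyclohex-2-en-1-ol (C1 epimers) | CC1=CC[C@H](C(C)=C)[C@@H](O[Si](C)(C)C(C)(C)C)C1(O)COCOC | intermediate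
8 | (4R,5R)-4-[(tert-butyldimethylsilyl)oxy]-3-[(methoxymethoxy)methyl]-2-methyl-5-(prop-1-en-2-yl)cyclohex-2-en-1-one | CC(=C)[C@H]1CC(=O)C(C)=C(COCOC)[C@@H]1O[Si](C)(C)C(C)(C)C | intermediate
9 | lithium (3S,4R,5R)-4-[(tert-butyldimethylsilyl)oxy]-3-[(methoxymethoxy)methyl]-2,3-dimethyl-5-(prop-1-en-2-yl)cyclohex-1-en-1-olate (not isolated) | CC(=C)[C@H]1CC(O[Li])=C(C)[C@@](C)(COCOC)[C@@H]1O[Si](C)(C)C(C)(C)C | intermediate
10 | (3S,4R,5R)-4-[(tert-butyldimethylsilyl)oxy]-3-[(methoxymethoxy)methyl]-2,3-dimethyl-5-(prop-1-en-2-yl)cyclohex-1-en-1-yl acetate | CC(=C)[C@H]1CC(OC(C)=O)=C(C)[C@@](C)(COCOC)[C@@H]1O[Si](C)(C)C(C)(C)C | intermediate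
11 | (3S,4R,5R)-4-hydroxy-3-[(methoxymethoxy)methyl]-2,3-dimethyl-5-(prop-1-en-2-yl)cyclohex-1-en-1-yl acetate | CC(=C)[C@H]1CC(OC(C)=O)=C(C)[C@@](C)(COCOC)[C@@H]1O | intermediate
12 | (3S,4R,5R)-3-[(methoxymethoxy)methyl]-2,3-dimethyl-4-[(methylsulfonyl)oxy]-5-(prop-1-en-2-yl)cyclohex-1-en-1-yl acetate | CC(=C)[C@H]1CC(OC(C)=O)=C(C)[C@@](C)(COCOC)[C@@H]1OS(C)(=O)=O | intermediate
13 | lithium (3S,4R,5R)-3-[(methoxymethoxy)methyl]-2,3-dimethyl-4-[(methylsulfonyl)oxy]-5-(prop-1-en-2-yl)cyclohex-1-en-1-olate (not isolated) | CC(=C)[C@H]1CC(O[Li])=C(C)[C@@](C)(COCOC)[C@@H]1OS(C)(=O)=O | intermediate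
14 | (1S,4S,5S,6S)-6-[(methoxymethoxy)methyl]-1,6-dimethyl-4-(prop-1-en-2-yl)bicyclo[3.1.0]hexan-2-one | CC(=C)[C@H]1CC(=O)[C@@]2(C)[C@@H]1[C@]2(C)COCOC | intermediate
15 | 4-(3-hydroxyprop-1-en-2-yl)-6-[(methoxymethoxy)methyl]-1,6-dimethylbicyclo[3.1.0]hexan-2-one (ring configuration as in 14; not isolated) | OCC(=C)[C@H]1CC(=O)[C@@]2(C)[C@@H]1[C@]2(C)COCOC | intermediate
16 | 6-[(methoxymethoxy)methyl]-1,6-dimethyl-4-(3-oxoprop-1-en-2-yl)bicyclo[3.1.0]hexan-2-one (ring configuration as in 14) | O=CC(=C)[C@H]1CC(=O)[C@@]2(C)[C@@H]1[C@]2(C)COCOC | intermediate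
17 | 4-(3-hydroxypent-1-en-2-yl)-6-[(methoxymethoxy)methyl]-1,6-dimethylbicyclo[3.1.0]hexan-2-one (carbinol epimers) | CCC(O)C(=C)[C@H]1CC(=O)[C@@]2(C)[C@@H]1[C@]2(C)COCOC | intermediate
18 | 4-{3-[(tert-butyldimethylsilyl)oxy]pent-1-en-2-yl}-6-[(methoxymethoxy)methyl]-1,6-dimethylbicyclo[3.1.0]hexan-2-one | CCC(O[Si](C)(C)C(C)(C)C)C(=C)[C@H]1CC(=O)[C@@]2(C)[C@@H]1[C@]2(C)COCOC | intermediate
19 | 4-{3-[(tert-butyldimethylsilyl)oxy]pent-1-en-2-yl}-6-[(methoxymethoxy)methyl]-1,3,6-trimethylbicyclo[3.1.0]hexan-2-one (C3 epimers) | CCC(O[Si](C)(C)C(C)(C)C)C(=C)[C@H]1C(C)C(=O)[C@@]2(C)[C@@H]1[C@]2(C)COCOC | intermediate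
20 | 4-{3-[(tert-butyldimethylsilyl)oxy]pent-1-en-2-yl}-6-[(methoxymethoxy)methyl]-1,3,6-trimethylbicyclo[3.1.0]hex-2-en-2-yl trifluoromethanesulfonate | CCC(O[Si](C)(C)C(C)(C)C)C(=C)[C@H]1C(C)=C(OS(=O)(=O)C(F)(F)F)[C@@]2(C)[C@@H]1[C@]2(C)COCOC | intermediate
21 | 4-{3-[(tert-butyldimethylsilyl)oxy]pent-1-en-2-yl}-6-(hydroxymethyl)-1,3,6-trimethylbicyclo[3.1.0]hex-2-en-2-yl trifluoromethanesulfonate | CCC(O[Si](C)(C)C(C)(C)C)C(=C)[C@H]1C(C)=C(OS(=O)(=O)C(F)(F)F)[C@@]2(C)[C@@H]1[C@]2(C)CO | intermediate
22 | (4-{3-[(tert-butyldimethylsilyl)oxy]pent-1-en-2-yl}-1,3,6-trimethylbicyclo[3.1.0]hex-2-en-6-yl)methanol | CCC(O[Si](C)(C)C(C)(C)C)C(=C)[C@H]1C(C)=C[C@@]2(C)[C@@H]1[C@]2(C)CO | intermediate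
23 | 4-{3-[(tert-butyldimethylsilyl)oxy]pent-1-en-2-yl}-1,3,6-trimethylbicyclo[3.1.0]hex-2-ene-6-carbaldehyde | CCC(O[Si](C)(C)C(C)(C)C)C(=C)[C@H]1C(C)=C[C@@]2(C)[C@@H]1[C@]2(C)C=O | intermediate
24 | methyl 2-methyl-3-oxopentanoate | CCC(=O)C(C)C(=O)OC | starting material
25 | sodium lithium C2,C4-dianion of methyl 2-methyl-3-oxopentanoate (not isolated) | [Na+].[Li+].C[CH-]C(=O)[C-](C)C(=O)OC | intermediate
26 | methyl 5-(4-{3-[(tert-butyldimethylsilyl)oxy]pent-1-en-2-yl}-1,3,6-trimethylbicyclo[3.1.0]hex-2-en-6-yl)-5-hydroxy-2,4-dimethyl-3-oxopentanoate (epimer mixture) | CCC(O[Si](C)(C)C(C)(C)C)C(=C)[C@H]1C(C)=C[C@@]2(C)[C@@H]1[C@]2(C)C(O)C(C)C(=O)C(C)C(=O)OC | intermediate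
27 | methyl 5-(4-{3-[(tert-butyldimethylsilyl)oxy]pent-1-en-2-yl}-1,3,6-trimethylbicyclo[3.1.0]hex-2-en-6-yl)-2,4-dimethyl-3,5-dioxopentanoate | CCC(O[Si](C)(C)C(C)(C)C)C(=C)[C@H]1C(C)=C[C@@]2(C)[C@@H]1[C@]2(C)C(=O)C(C)C(=O)C(C)C(=O)OC | intermediate
28 | 6-(4-{3-[(tert-butyldimethylsilyl)oxy]pent-1-en-2-yl}-1,3,6-trimethylbicyclo[3.1.0]hex-2-en-6-yl)-4-hydroxy-3,5-dimethyl-2H-pyran-2-one | CCC(O[Si](C)(C)C(C)(C)C)C(=C)[C@H]1C(C)=C[C@@]2(C)[C@@H]1[C@]2(C)c1oc(=O)c(C)c(O)c1C | intermediate
29 | 6-(4-{3-[(tert-butyldimethylsilyl)oxy]pent-1-en-2-yl}-1,3,6-trimethylbicyclo[3.1.0]hex-2-en-6-yl)-2-methoxy-3,5-dimethyl-4H-pyran-4-one | CCC(O[Si](C)(C)C(C)(C)C)C(=C)[C@H]1C(C)=C[C@@]2(C)[C@@H]1[C@]2(C)c1oc(OC)c(C)c(=O)c1C | intermediate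
30 | 6-[4-(3-hydroxypent-1-en-2-yl)-1,3,6-trimethylbicyclo[3.1.0]hex-2-en-6-yl]-2-methoxy-3,5-dimethyl-4H-pyran-4-one (carbinol epimers) | CCC(O)C(=C)[C@H]1C(C)=C[C@@]2(C)[C@@H]1[C@]2(C)c1oc(OC)c(C)c(=O)c1C | intermediate
31 | 2-methoxy-3,5-dimethyl-6-[(1S,4R,5R,6S)-1,3,6-trimethyl-4-(3-oxopent-1-en-2-yl)bicyclo[3.1.0]hex-2-en-6-yl]-4H-pyran-4-one | C=C(C(=O)CC)[C@H]1C(C)=C[C@@]2(C)[C@@H]1[C@]2(C)c1oc(OC)c(C)c(=O)c1C | target

## Step count and least certain steps

Total step count: 22. Longest linear sequence: 22 steps, from 1 to 31; 5 and 24 are used as purchased.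

**Step 8 (key step).** The most likely failure is attack of the alkyllithium on the sulfonate ester (deprotonation of its methyl group or cleavage at sulfur) before or alongside cleavage of the enol ester. A second risk is proton exchange between the enolate and ketone already formed, which would let the enolate move to the other α-carbon, and closure at the neopentyl-type centre may also be slow. The fallback sets out from 12: K2CO3 in MeOH at 0 °C removes the acetyl group and gives the keto sulfonate 3-[(methoxymethoxy)methyl]-2,3-dimethyl-4-[(methylsulfonyl)oxy]-5-(prop-1-en-2-yl)cyclohexan-1-one F1. KOt-Bu in t-BuOH/THF then closes the cyclopropane through the more substituted enolate under equilibrating conditions, with no carbon nucleophile present, and the route is rejoined at 14.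

**Step 5.** The most likely failure is sluggish methyl transfer to the tetrasubstituted, γ-branched enone, with enolisation or reduction taking over; partial attack from the face of the isopropenyl group is the second risk. The fallback sets out from 8 and uses silyl-accelerated addition (Me2CuLi with Me3SiCl, THF, −78 °C) to give the trimethylsilyl enol ether {[4-[(tert-butyldimethylsilyl)oxy]-3-[(methoxymethoxy)methyl]-2,3-dimethyl-5-(prop-1-en-2-yl)cyclohex-1-en-1-yl]oxy}trimethylsilane F2. MeLi cleaves F2 to the same lithium enolate 9, and Ac2O then gives 10, where the route is rejoined.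

**Step 9.** The most likely failure is oxidation at the wrong place, either α to the ring ketone or by ene attack at the tertiary C4–H, or incomplete conversion that leaves mixtures. The fallback sets out from 14 and changes the mode of functionalisation. Ene-type chlorination of the isopropenyl group with hypochlorous acid (Ca(OCl)2, CO2, CH2Cl2/H2O) gives the allylic chloride 4-(3-chloroprop-1-en-2-yl)-6-[(methoxymethoxy)methyl]-1,6-dimethylbicyclo[3.1.0]hexan-2-one F3. Oxidation of F3 with N-methylmorpholine N-oxide (Kornblum type) gives the enal 16, where the route is rejoined.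

**Step 14.** The most likely failure is loss of the allylic silyl ether together with the acetal, or incomplete cleavage of the neopentyl-type acetal. The fallback sets out from 20 and gives up selectivity on purpose. HCl in MeOH removes both groups to give the diol 6-(hydroxymethyl)-4-(3-hydroxypent-1-en-2-yl)-1,3,6-trimethylbicyclo[3.1.0]hex-2-en-2-yl trifluoromethanesulfonate F4. TBSOTf with 2,6-lutidine silylates both hydroxyls to the bis-silyl ether 4-{3-[(tert-butyldimethylsilyl)oxy]pent-1-en-2-yl}-6-{[(tert-butyldimethylsilyl)oxy]methyl}-1,3,6-trimethylbicyclo[3.1.0]hex-2-en-2-yl trifluoromethanesulfonate F5. HF·pyridine buffered with pyridine then frees only the primary alcohol, and the route is rejoined at 21.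

**Step 20.** The most likely failure is methylation at the 4-hydroxyl oxygen instead of the lactone carbonyl oxygen, or acid-induced opening of the vinylcyclopropane if the triflic acid is not scavenged fast enough. The fallback sets out from 27 and avoids the methylation altogether. Cyclodehydration with PPh3/CCl4 (Appel-type activation of the δ-enol, closure through the ester carbonyl oxygen with loss of water) keeps the ester methoxy group and returns to the route at 29. It makes no new compound (F0).

## Further compounds

F1 | step 8 | 3-[(methoxymethoxy)methyl]-2,3-dimethyl-4-[(methylsulfonyl)oxy]-5-(prop-1-en-2-yl)cyclohexan-1-one (C2 epimers; other centres as in 12) | CC(=C)[C@H]1CC(=O)C(C)[C@@](C)(COCOC)[C@@H]1OS(C)(=O)=O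
F2 | step 5 | {[4-[(tert-butyldimethylsilyl)oxy]-3-[(methoxymethoxy)methyl]-2,3-dimethyl-5-(prop-1-en-2-yl)cyclohex-1-en-1-yl]oxy}trimethylsilane (centres as in 10) | CC(=C)[C@H]1CC(O[Si](C)(C)C)=C(C)[C@@](C)(COCOC)[C@@H]1O[Si](C)(C)C(C)(C)C
F3 | step 9 | 4-(3-chloroprop-1-en-2-yl)-6-[(methoxymethoxy)methyl]-1,6-dimethylbicyclo[3.1.0]hexan-2-one (ring configuration as in 14) | ClCC(=C)[C@H]1CC(=O)[C@@]2(C)[C@@H]1[C@]2(C)COCOC
F4 | step 14 | 6-(hydroxymethyl)-4-(3-hydroxypent-1-en-2-yl)-1,3,6-trimethylbicyclo[3.1.0]hex-2-en-2-yl trifluoromethanesulfonate | CCC(O)C(=C)[C@H]1C(C)=C(OS(=O)(=O)C(F)(F)F)[C@@]2(C)[C@@H]1[C@]2(C)CO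
F5 | step 14 | 4-{3-[(tert-butyldimethylsilyl)oxy]pent-1-en-2-yl}-6-{[(tert-butyldimethylsilyl)oxy]methyl}-1,3,6-trimethylbicyclo[3.1.0]hex-2-en-2-yl trifluoromethanesulfonate | CCC(O[Si](C)(C)C(C)(C)C)C(=C)[C@H]1C(C)=C(OS(=O)(=O)C(F)(F)F)[C@@]2(C)[C@@H]1[C@]2(C)CO[Si](C)(C)C(C)(C)C
F0 | step 20 | none | none
A1 | alternative 1 | 3,5-dimethylpyridine | Cc1cncc(C)c1
A2 | alternative 1 | tert-butyldimethyl({4,6,7-trimethyl-3-[(trimethylsilyl)ethynyl]-2-azabicyclo[4.1.0]hept-4-en-7-yl}methoxy)silane (C7 methyl over the six-membered ring; alkynyl anti to the cyclopropane) | C[Si](C)(C)C#C[C@H]1C(C)=C[C@@]2(C)[C@@H](N1)[C@]2(C)CO[Si](C)(C)C(C)(C)C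
A3 | alternative 1 | tert-butyldimethyl({1,3,6-trimethyl-4-[(trimethylsilyl)ethynyl]bicyclo[3.1.0]hex-2-en-6-yl}methoxy)silane | C[Si](C)(C)C#C[C@H]1C(C)=C[C@@]2(C)[C@@H]1[C@]2(C)CO[Si](C)(C)C(C)(C)C
A4 | alternative 2 | 1,3-dimethylcyclopenta-1,3-diene | CC1=CC(C)=CC1
A5 | alternative 2 | chloro(methyl)ketene, 2-chloroprop-1-en-1-one | CC(Cl)=C=O
A6 | alternative 2 | 7-chloro-1,3,7-trimethylbicyclo[3.2.0]hept-2-en-6-one (chlorine exo; C7 methyl endo) | C1C(C)=C[C@@]2(C)[C@@H]1C(=O)[C@]2(C)Cl
A7 | alternative 2 | methyl 1,3,6-trimethylbicyclo[3.1.0]hex-2-ene-6-carboxylate (C6 methyl endo; ester exo) | C1C(C)=C[C@@]2(C)[C@@H]1[C@]2(C)C(=O)OC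
A8 | alternative 3 | tert-butyl{[(E)-1-(4-methoxybenzyloxy)-2,3,5-trimethylhept-2-en-6-yn-4-yl]oxy}dimethylsilane (C5 epimers) | C#CC(C)[C@@H](O[Si](C)(C)C(C)(C)C)/C(C)=C(\C)COCc1ccc(OC)cc1
A9 | alternative 3 | tert-butyl{[6-(4-methoxybenzyloxymethyl)-1,3,6-trimethylbicyclo[3.1.0]hex-3-en-2-yl]oxy}dimethylsilane (silyloxy anti to the cyclopropane; C6 methyl endo) | C1=C(C)[C@@H](O[Si](C)(C)C(C)(C)C)[C@@]2(C)[C@@H]1[C@]2(C)COCc1ccc(OC)cc1
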